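**Retrosynthetic overview**
1. Target 36 ⇐ seco aldehyde/dienyl iodide 34: the ten-membered ring is closed last at C2–C3 by an electroreductive Cr/Ni Nozaki–Hiyama–Kishi (NHK) reaction, which also sets C2.
2. 34 ⇐ alkynyl lactone 31: C5=C6 by Ru-catalysed trans-hydrostannation of the C5≡C6 alkyne, C4–C5 by Stille coupling with (Z)-1,2-diiodoethene.
3. Butanolide ⇐ aldehyde 17 + bromoenyne 21: electrochemical NHK coupling (C8–C9, sets C9), OsO4 dihydroxylation/lactonisation (C8, C7), kinetic enolate protonation (C17).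
4. Cyclohexane 11 ⇐ D-galactal: enonolactone, cuprate addition (C11) with Ireland–Claisen ring contraction (C1, C10); the C12 hydroxyl directs the epoxide and is inverted to the acetate later.
5. Ring order: cyclohexane, then butanolide, then ten-membered carbocycle.

Assumption: 1, 7, 18, 20 and 33 are taken as purchasable; 20 is used as the racemate because C17 is set in step 15.
Labels C1–C20 follow briarane numbering of the target (C15 = methyl on C1, C16 = CH2OH on C5, C18 = methyl on C17, C19 = lactone carbonyl, C20 = methyl on C11). On the cyclohexane ring, β is the face of the C15 methyl and α the opposite face.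

**Route**

Step 1
Reactants: 1 D-galactal
Product: 3 3-O-acetyl-4,6-O-(di-tert-butylsilanediyl)-D-galactal, via silylene 2 (not isolated)
Conditions: tBu2Si(OTf)2, pyridine, DMF, −40 °C; then Ac2O, DMAP (cat.), 0 °C to rt
Reagents that add atoms: di-tert-butylsilyl bis(trifluoromethanesulfonate) CC(C)(C)[Si](OS(=O)(=O)C(F)(F)F)(OS(=O)(=O)C(F)(F)F)C(C)(C)C; acetic anhydride CC(=O)OC(C)=O
Why: The cis-disposed 4-OH/6-OH pair closes the six-membered silylene selectively and the remaining allylic 3-OH is then acylated (silyl protection, then esterification); no stereocentre changes.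

Step 2
Reactants: 3 3-O-acetyl-4,6-O-(di-tert-butylsilanediyl)-D-galactal
Product: 4 silylene-protected enonolactone
Conditions: mCPBA, BF3·OEt2 (cat.), CH2Cl2, −20 °C
Reagents that add atoms: 3-chloroperoxybenzoic acid OOC(=O)c1cccc(Cl)c1
Why: Oxidative Ferrier rearrangement: the allylic C3 acetate is ionised, the peracid adds at C1 and the anomeric perester fragments to the α,β-unsaturated δ-lactone, leaving the two sugar stereocentres (future C12 and C13) untouched.

Step 3
Reactants: 4 silylene-protected enonolactone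
Product: 5 primary alcohol with C12 fluorosilyl ether
Conditions: BF3·SMe2, CH2Cl2, 0 °C; aq. work-up
Reagents that add atoms: boron trifluoride–dimethyl sulfide C[S+](C)[B-](F)(F)F
Why: Regioselective silylene ring opening puts fluoride on silicon and frees the less hindered primary oxygen, while the secondary C12 oxygen stays silylated (selective silyl ether cleavage).

Step 4
Reactants: 5 primary alcohol with C12 fluorosilyl ether
Product: 6 lactone aldehyde
Conditions: Dess–Martin periodinane, CH2Cl2, 0 °C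
Reagents that add atoms: none
Why: Dess–Martin oxidation gives the aldehyde under neutral conditions that spare the enonolactone and do not epimerise the adjacent C13 centre.

Step 5
Reactants: 6 lactone aldehyde; 7 ethyl 2-(diphenoxyphosphoryl)propanoate
Product: 8 lactone (Z)-enoate
Conditions: NaI, DBU, THF, −78 to 0 °C
Reagents that add atoms: none
Why: Ando-type Z-selective Horner–Wadsworth–Emmons olefination places the ester carbon (C2) cis to C13 across the new C14=C1 bond, the geometry that the Claisen step converts into the C1 configuration.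

Step 6
Reactants: 8 lactone (Z)-enoate
Product: 11 cyclohexene hydroxy acid ethyl ester, via ketene silyl acetal 9 (not isolated), via silyl ester 10 (not isolated)
Conditions: Me2CuLi, TMSCl, THF, −78 °C; toluene, 90 °C; TBAF, THF, 0 °C; aq. NH4Cl
Reagents that add atoms: lithium dimethylcuprate [Li+].C[Cu-]C
Why: Cuprate conjugate addition anti to the C12 silyloxy and C13 alkenyl groups sets C11 and gives the cyclic ketene silyl acetal, whose Ireland–Claisen ring contraction through the lactone-enforced boat transition state forms C1–C10 with the (Z)-ester carbon on the face opposite the C9 carboxyl, setting C1 and C10; fluoride then removes both silyl groups.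

Step 7
Reactants: 11 cyclohexene hydroxy acid ethyl ester
Product: 14 silyl ether acid, via dihydroxy acid 12 (not isolated), via bis-silyl compound 13 (not isolated)
Conditions: NaH, THF, 0 °C; LiBH4, MeOH, 40 °C; then TESCl, imidazole, DMF, 0 °C; aq. NaHCO3/MeOH work-up
Reagents that add atoms: chlorotriethylsilane CC[Si](Cl)(CC)CC
Why: Chemoselective LiBH4 reduction of the neopentylic ethyl ester beside the sodium carboxylate (inert to borohydride) is followed by silylation of the primary alcohol; the silyl ester falls off on work-up and the hindered secondary 12-OH stays free.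

Step 8
Reactants: 14 silyl ether acid
Product: 15 epoxy acid
Conditions: VO(acac)2 (cat.), tBuOOH, CH2Cl2, 0 °C to rt
Reagents that add atoms: tert-butyl hydroperoxide CC(C)(C)OO
Why: Hydroxyl-directed vanadium-catalysed epoxidation delivers oxygen to the C13=C14 face syn to the allylic 12α-OH and gives the 13α,14α-epoxide.

Step 9
Reactants: 15 epoxy acid
Product: 16 S-ethyl thioester
Conditions: EtSH, EDC·HCl, DMAP (cat.), CH2Cl2, 0 °C
Reagents that add atoms: ethanethiol CCS
Why: Carbodiimide (Steglich-type) thioesterification activates only the acid; the trans-disposed 12-OH cannot lactonise.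

Step 10
Reactants: 16 S-ethyl thioester
Product: 17 cyclohexane aldehyde
Conditions: Et3SiH, Pd/C (10%), acetone, rt
Reagents that add atoms: none
Why: Fukuyama reduction stops at the aldehyde and spares epoxide and silyl ether; no lactol forms because C9 (β) and 12-OH (α) are trans.

Step 11
Reactants: 18 tert-butyldimethyl(prop-2-yn-1-yloxy)silane
Product: 19 bromoalkyne
Conditions: NBS, AgNO3 (cat.), acetone, rt
Reagents that add atoms: N-bromosuccinimide O=C1CCC(=O)N1Br
Why: Silver-catalysed electrophilic bromination of the terminal alkyne C–H.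

Step 12
Reactants: 19 bromoalkyne; 20 methyl 2-methylbut-3-ynoate
Product: 21 (Z)-bromoenyne ester
Conditions: Pd(OAc)2 (5 mol%), MeCN, rt
Reagents that add atoms: none
Why: Palladium-catalysed cis-bromoalkynylation adds the alkynyl group to the terminal carbon and bromine to the internal carbon of 20 on the same side, fixing bromine (the future C9 site) cis to C6.

Step 13
Reactants: 17 cyclohexane aldehyde; 21 (Z)-bromoenyne ester
Product: 22 coupled enyne silyl ether
Conditions: CrCl3 (20 mol%), NiCl2·DME (2 mol%), 4,4'-di-tert-butyl-2,2'-bipyridine (3 mol%), TMSCl, Bu4NBr, DMF, Al anode, Ni-foam cathode, constant current, rt; pH 7 work-up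
Reagents that add atoms: chlorotrimethylsilane C[Si](C)(C)Cl
Why: Electrochemical Nozaki–Hiyama–Kishi coupling (catalytic chromium turned over at the cathode, alkoxide released by the chlorosilane) adds the alkenyl group with retained geometry to the C9 aldehyde in the Felkin–Anh sense, anti to the quaternary C1, which sets 9S; in situ silylation of O9 blocks its lactonisation onto the ester.

Step 14
Reactants: 22 coupled enyne silyl ether
Product: 25 hydroxy lactone, via diol ester 23 (not isolated), via silyl lactone 24 (not isolated)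
Conditions: OsO4 (5 mol%), NMO, acetone/H2O, rt; then aq. citric acid, THF
Reagents that add atoms: N-methylmorpholine N-oxide C[N+]1([O-])CCOCC1; water O
Why: Upjohn dihydroxylation of the only alkene occurs anti to the allylic C9 oxygen (Kishi's empirical rule) and syn across the alkene in which C6 is cis to C9, which sets C8 and C7 as in the target; the C7 hydroxyl, the only free γ-hydroxyl, closes the lactone on the methyl ester and acid removes the trimethylsilyl group.

Step 15
Reactants: 25 hydroxy lactone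
Product: 27 hydroxy lactone single C17 epimer, via lithium enolate 26 (not isolated)
Conditions: LiN(iPr)2 (5 equiv), THF, −78 °C; then AcOH, −78 °C
Reagents that add atoms: none
Why: Stereoselective kinetic protonation of the lithium lactone enolate on the face of the C8 lithium alkoxide, anti to the C9 branch, converges both C17 epimers to the one with the C18 methyl trans to 8-OH.

Step 16
Reactants: 27 hydroxy lactone single C17 epimer
Product: 28 12β-acetate
Conditions: AcOH, PPh3, DIAD, toluene, 0 °C to rt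
Reagents that add atoms: acetic acid CC(=O)O
Why: Mitsunobu inversion: SN2 displacement of the activated 12α-oxygen by acetate gives the 12β-acetate trans to the epoxide, while the neopentylic 9-OH and the tertiary 8-OH are too hindered to react.

Step 17
Reactants: 28 12β-acetate
Product: 29 9,12-diacetate
Conditions: Ac2O, DMAP, pyridine, CH2Cl2, rt
Reagents that add atoms: acetic anhydride CC(=O)OC(C)=O
Why: DMAP-catalysed acetylation of the secondary 9-OH; the tertiary 8-OH is not acylated.

Step 18
Reactants: 29 9,12-diacetate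
Product: 30 C2 aldehyde
Conditions: (COCl)2, DMSO, CH2Cl2, −78 to −30 °C; then Et3N
Reagents that add atoms: none
Why: Direct Swern oxidation of the primary triethylsilyl ether gives the neopentylic aldehyde and leaves the tert-butyldimethylsilyl ether, acetates, lactone and epoxide intact.

Step 19
Reactants: 30 C2 aldehyde
Product: 31 propargylic alcohol
Conditions: HF·pyridine, pyridine, THF, 0 °C
Reagents that add atoms: none
Why: Buffered fluoride desilylation frees the 16-OH that steers the next step.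

Step 20
Reactants: 31 propargylic alcohol
Product: 32 alkenylstannane
Conditions: Bu3SnH, [(C5Me5)RuCl]4 (2.5 mol%), CH2Cl2, rt
Reagents that add atoms: tributyltin hydride CCCC[SnH](CCCC)CCCC
Why: Ruthenium-catalysed trans-hydrostannation: the protic propargylic 16-OH steers tin to C5, and trans addition of H and Sn places tin (the future C4 site) cis to C7.

Step 21
Reactants: 32 alkenylstannane; 33 (Z)-1,2-diiodoethene
Product: 34 dienyl iodide aldehyde
Conditions: 33 (5 equiv), Pd2(dba)3 (5 mol%), AsPh3 (20 mol%), CuI (10 mol%), DMF, rt, dark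
Reagents that add atoms: none
Why: Stille coupling proceeds with retention at both alkenyl partners, and the excess of 33 limits it to mono-coupling, giving the (3Z,5E)-dienyl iodide.

Step 22
Reactants: 34 dienyl iodide aldehyde
Product: 36 target briarane, via silyl ether 35 (not isolated)
Conditions: CrCl3 (20 mol%), NiCl2·DME (5 mol%), 2,9-dimethyl-1,10-phenanthroline (6 mol%), TMSCl, Bu4NBr, DMF (1 mM, slow addition), Al anode, Ni-foam cathode, constant current, rt; then aq. citric acid
Reagents that add atoms: none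
Why: Proposed new method: cathodic reduction regenerates divalent chromium from CrCl3 while zerovalent nickel inserts into the (Z)-dienyl C–I bond and passes the alkenyl group to chromium, the alkenylchromium adds intramolecularly to the neopentylic C2 aldehyde under high dilution and TMSCl frees chromium from the alkoxide, so the ten-membered ring closes at C2–C3 with the diene geometry kept and C2 set by Felkin–Anh attack anti to C10 with the carbonyl oxygen turned toward the C14 epoxide oxygen (predicted 2R); the closest known reaction types are the intermolecular electrochemical NHK coupling and stoichiometric CrCl2/NiCl2 NHK macrocyclisations.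

**Compound list**
1 | D-galactal (1,5-anhydro-2-deoxy-D-lyxo-hex-1-enitol) | C1=CO[C@@H]([C@@H]([C@@H]1O)O)CO | starting material
2 | 4,6-O-(di-tert-butylsilanediyl)-D-galactal | C1=CO[C@H]2[C@@H]([C@@H]1O)O[Si](C(C)(C)C)(C(C)(C)C)OC2 | intermediate
3 | 3-O-acetyl-4,6-O-(di-tert-butylsilanediyl)-D-galactal | C1=CO[C@H]2[C@@H]([C@@H]1OC(C)=O)O[Si](C(C)(C)C)(C(C)(C)C)OC2 | intermediate
4 | 4,6-O-(di-tert-butylsilanediyl)-2,3-dideoxy-D-threo-hex-2-enono-1,5-lactone | O=C1C=C[C@H]2O[Si](C(C)(C)C)(C(C)(C)C)OC[C@H]2O1 | intermediate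
5 | 2,3-dideoxy-4-O-[di-tert-butyl(fluoro)silyl]-D-threo-hex-2-enono-1,5-lactone (6-OH free) | O=C1C=C[C@@H](O[Si](F)(C(C)(C)C)C(C)(C)C)[C@@H](CO)O1 | intermediate
6 | C6 aldehyde of 5 (the CH2OH group oxidised to CHO) | O=C1C=C[C@@H](O[Si](F)(C(C)(C)C)C(C)(C)C)[C@@H](C=O)O1 | intermediate
7 | ethyl 2-(diphenoxyphosphoryl)propanoate | CCOC(=O)C(C)P(=O)(Oc1ccccc1)Oc1ccccc1 | starting material
8 | enonolactone carrying on the ring O-carbon (C13) a (Z)-CH=C(CH3)CO2Et group (ester cis to C13) and on C12 the fluorosilyl ether (cis to the side chain) | O=C1C=C[C@@H](O[Si](F)(C(C)(C)C)C(C)(C)C)[C@@H](/C=C(\C(=O)OCC)C)O1 | intermediate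
9 | cyclic ketene trimethylsilyl acetal of the C11-methyl lactone (methyl trans to the C12 silyloxy and C13 alkenyl groups) | C[Si](C)(C)OC1=C[C@H](C)[C@@H](O[Si](F)(C(C)(C)C)C(C)(C)C)[C@@H](/C=C(\C(=O)OCC)C)O1 | intermediate
10 | trimethylsilyl ester of the ring-contracted cyclohexene acid (C12 fluorosilyl ether) | CC(C)(C)[Si](F)(O[C@@H]1[C@@H](C)[C@@H](C(=O)O[Si](C)(C)C)[C@](C)(C(=O)OCC)C=C1)C(C)(C)C | intermediate
11 | cyclohex-13-ene: C1 β-CH3 and α-CO2Et (C2); C10 β-CO2H (C9); C11 β-CH3; C12 α-OH | O[C@@H]1[C@@H](C)[C@@H](C(=O)O)[C@](C)(C(=O)OCC)C=C1 | intermediate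
12 | as 11 with C2 reduced to CH2OH | O[C@@H]1[C@@H](C)[C@@H](C(=O)O)[C@](C)(CO)C=C1 | intermediate
13 | as 12 with the C2 oxygen and the C9 carboxyl both triethylsilylated | O[C@@H]1[C@@H](C)[C@@H](C(=O)O[Si](CC)(CC)CC)[C@](C)(CO[Si](CC)(CC)CC)C=C1 | intermediate
14 | acid: C2 as CH2OSiEt3; C9 CO2H; 12α-OH; C13=C14 | O[C@@H]1[C@@H](C)[C@@H](C(=O)O)[C@](C)(CO[Si](CC)(CC)CC)C=C1 | intermediate
15 | 13α,14α-epoxide of 14 (epoxide cis to 12-OH) | O[C@@H]1[C@@H](C)[C@@H](C(=O)O)[C@](C)(CO[Si](CC)(CC)CC)[C@@H]2O[C@H]12 | intermediate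
16 | S-ethyl thioester of 15 at C9 | O[C@@H]1[C@@H](C)[C@@H](C(=O)SCC)[C@](C)(CO[Si](CC)(CC)CC)[C@@H]2O[C@H]12 | intermediate
17 | C9 aldehyde: 13α,14α-epoxide; 12α-OH; C2 as CH2OSiEt3 | O[C@@H]1[C@@H](C)[C@@H](C=O)[C@](C)(CO[Si](CC)(CC)CC)[C@@H]2O[C@H]12 | intermediate
18 | tert-butyldimethyl(prop-2-yn-1-yloxy)silane | C#CCO[Si](C)(C)C(C)(C)C | starting material
19 | (3-bromoprop-2-yn-1-yloxy)(tert-butyl)dimethylsilane | BrC#CCO[Si](C)(C)C(C)(C)C | intermediate
20 | methyl 2-methylbut-3-ynoate (racemic) | C#CC(C)C(=O)OC | starting material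
21 | methyl (Z)-3-bromo-7-[(tert-butyldimethylsilyl)oxy]-2-methylhept-3-en-5-ynoate (C17 racemic) | COC(=O)C(C)/C(Br)=C/C#CCO[Si](C)(C)C(C)(C)C | intermediate
22 | coupled product: 9S-type C9–OSiMe3; C8=C7 with C9 cis to the C6 alkynyl group; methyl ester at C19; C17 epimer mixture | O[C@@H]1[C@@H](C)[C@@H]([C@H](O[Si](C)(C)C)/C(C(C)C(=O)OC)=C\C#CCO[Si](C)(C)C(C)(C)C)[C@](C)(CO[Si](CC)(CC)CC)[C@@H]2O[C@H]12 | intermediate
23 | 7,8-diol methyl ester (C7 and C8 as in the target; 9-OSiMe3) | O[C@@H]1[C@@H](C)[C@@H]([C@H](O[Si](C)(C)C)[C@@](O)(C(C)C(=O)OC)[C@H](O)C#CCO[Si](C)(C)C(C)(C)C)[C@](C)(CO[Si](CC)(CC)CC)[C@@H]2O[C@H]12 | intermediate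
24 | C19–O7 γ-lactone with 8-OH and 9-OSiMe3 | O[C@@H]1[C@@H](C)[C@@H]([C@H](O[Si](C)(C)C)[C@]3(O)[C@@H](C#CCO[Si](C)(C)C(C)(C)C)OC(=O)C3C)[C@](C)(CO[Si](CC)(CC)CC)[C@@H]2O[C@H]12 | intermediate
25 | lactone triol (8-OH; 9-OH; 12α-OH); C17 epimer mixture | O[C@@H]1[C@@H](C)[C@@H]([C@H](O)[C@]3(O)[C@@H](C#CCO[Si](C)(C)C(C)(C)C)OC(=O)C3C)[C@](C)(CO[Si](CC)(CC)CC)[C@@H]2O[C@H]12 | intermediate
26 | tetralithium salt of 25 (three alkoxides and the lactone enolate) | [Li]O[C@@H]1[C@@H](C)[C@@H]([C@H](O[Li])[C@]3(O[Li])[C@@H](C#CCO[Si](C)(C)C(C)(C)C)OC(O[Li])=C3C)[C@](C)(CO[Si](CC)(CC)CC)[C@@H]2O[C@H]12 | intermediate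
27 | lactone triol, single C17 epimer (C18 methyl trans to 8-OH) | O[C@@H]1[C@@H](C)[C@@H]([C@H](O)[C@]3(O)[C@@H](C#CCO[Si](C)(C)C(C)(C)C)OC(=O)[C@@H]3C)[C@](C)(CO[Si](CC)(CC)CC)[C@@H]2O[C@H]12 | intermediate
28 | 12β-acetate (C12 inverted; trans to the epoxide) | CC(=O)O[C@H]1[C@@H](C)[C@@H]([C@H](O)[C@]3(O)[C@@H](C#CCO[Si](C)(C)C(C)(C)C)OC(=O)[C@@H]3C)[C@](C)(CO[Si](CC)(CC)CC)[C@@H]2O[C@H]12 | intermediate
29 | 9,12-diacetate | CC(=O)O[C@H]1[C@@H](C)[C@@H]([C@H](OC(C)=O)[C@]3(O)[C@@H](C#CCO[Si](C)(C)C(C)(C)C)OC(=O)[C@@H]3C)[C@](C)(CO[Si](CC)(CC)CC)[C@@H]2O[C@H]12 | intermediate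
30 | C2 aldehyde of 29 | CC(=O)O[C@H]1[C@@H](C)[C@@H]([C@H](OC(C)=O)[C@]3(O)[C@@H](C#CCO[Si](C)(C)C(C)(C)C)OC(=O)[C@@H]3C)[C@](C)(C=O)[C@@H]2O[C@H]12 | intermediate
31 | as 30 with free 16-OH (propargylic alcohol) | CC(=O)O[C@H]1[C@@H](C)[C@@H]([C@H](OC(C)=O)[C@]3(O)[C@@H](C#CCO)OC(=O)[C@@H]3C)[C@](C)(C=O)[C@@H]2O[C@H]12 | intermediate
32 | C5 tributylstannyl alkene (tin cis to C7; 16-OH free) | CC(=O)O[C@H]1[C@@H](C)[C@@H]([C@H](OC(C)=O)[C@]3(O)[C@@H](/C=C(\[Sn](CCCC)(CCCC)CCCC)CO)OC(=O)[C@@H]3C)[C@](C)(C=O)[C@@H]2O[C@H]12 | intermediate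
33 | (Z)-1,2-diiodoethene | I/C=C\I | starting material
34 | (3Z,5E)-dienyl iodide (iodine on C3) with C2 aldehyde | CC(=O)O[C@H]1[C@@H](C)[C@@H]([C@H](OC(C)=O)[C@]3(O)[C@@H](/C=C(CO)\C=C/I)OC(=O)[C@@H]3C)[C@](C)(C=O)[C@@H]2O[C@H]12 | intermediate
35 | 2-O-trimethylsilyl ether of the target | CC(=O)O[C@H]1[C@@H](C)[C@H]2[C@H](OC(C)=O)[C@]3(O)[C@@H](/C=C(CO)\C=C/[C@@H](O[Si](C)(C)C)[C@]2(C)[C@@H]2O[C@H]12)OC(=O)[C@@H]3C | intermediate
36 | target: (1R,2R,3Z,5E,7R,8R,9S,10R,11S,12S,13R,14S,17R)-9,12-diacetoxy-13,14-epoxy-2,8,16-trihydroxybriara-3,5-diene γ-lactone (C19 carbonyl to O–C7) | CC(=O)O[C@H]1[C@@H](C)[C@H]2[C@H](OC(C)=O)[C@]3(O)[C@@H](/C=C(CO)\C=C/[C@@H](O)[C@]2(C)[C@@H]2O[C@H]12)OC(=O)[C@@H]3C | target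

**Step count and risks**
Total step count: 22. Longest linear sequence: 20 (steps 1–10 and 13–22; steps 11 and 12 make fragment 21).

The three steps most likely to fail:

Step 6 (tandem cuprate addition and Ireland–Claisen ring contraction). The cuprate may attack the side-chain enoate, or the boat rearrangement onto the ester-bearing alkene terminus may be slow. Fallback, setting out from 5: add Me2CuLi/TMSCl to the enonolactone before the side chain exists to give the saturated methyl lactone alcohol F1. Oxidise with Dess–Martin periodinane to the saturated lactone aldehyde F2, then carry out the Ando olefination with 7 to the saturated lactone (Z)-enoate F3. Generate the ketene silyl acetal separately with LiN(iPr)2/TMSCl–Et3N at −100 °C and heat in toluene (classical Ireland–Claisen ring contraction through 9 and 10), then TBAF; the route is rejoined at 11.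

Step 16 (Mitsunobu inversion at the hindered epoxy alcohol C12 beside a free 8,9-diol). Fallback, setting out from 27: replace the redox condensation by a discrete sulfonate displacement. Tf2O/pyridine at −40 °C gives the C12 triflate F4, which is displaced with CsOAc/18-crown-6 in toluene with inversion; the route is rejoined at 28.

Step 22 (the proposed electroreductive NHK macrocyclisation). Fallback with known chemistry that closes the ring at C4–C5 instead, setting out from 31: intermolecular NHK addition (CrCl2, NiCl2 cat., DMSO) of (Z)-(2-iodovinyl)trimethylsilane to the C2 aldehyde gives the C2 carbinol vinylsilane F5 (same Felkin–Anh sense). N-iodosuccinimide in hexafluoroisopropanol gives the (Z)-vinyl iodide F6. Trans-hydrostannation with Bu3SnH/[(C5Me5)RuCl]4 gives the iodo stannane F7, and an intramolecular Stille coupling (Pd2(dba)3, AsPh3, DMF, high dilution) forms the diene and the ten-membered ring; the route is rejoined at 36.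

**Further compounds**
F1 | step 6 | saturated C11-methyl lactone alcohol (methyl trans to the C12 silyloxy group; 6-OH free) | O=C1C[C@H](C)[C@@H](O[Si](F)(C(C)(C)C)C(C)(C)C)[C@@H](CO)O1
F2 | step 6 | saturated C11-methyl lactone aldehyde | O=C1C[C@H](C)[C@@H](O[Si](F)(C(C)(C)C)C(C)(C)C)[C@@H](C=O)O1
F3 | step 6 | saturated C11-methyl lactone (Z)-enoate | O=C1C[C@H](C)[C@@H](O[Si](F)(C(C)(C)C)C(C)(C)C)[C@@H](/C=C(\C(=O)OCC)C)O1
F4 | step 16 | 12α-trifluoromethanesulfonate of 27 | O=S(=O)(O[C@@H]1[C@@H](C)[C@@H]([C@H](O)[C@]3(O)[C@@H](C#CCO[Si](C)(C)C(C)(C)C)OC(=O)[C@@H]3C)[C@](C)(CO[Si](CC)(CC)CC)[C@@H]2O[C@H]12)C(F)(F)F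
F5 | step 22 | C2 carbinol (2R) bearing a (Z)-2-(trimethylsilyl)vinyl group (C3=C4) | CC(=O)O[C@H]1[C@@H](C)[C@@H]([C@H](OC(C)=O)[C@]3(O)[C@@H](C#CCO)OC(=O)[C@@H]3C)[C@](C)([C@H](O)/C=C\[Si](C)(C)C)[C@@H]2O[C@H]12
F6 | step 22 | C2 carbinol bearing a (Z)-2-iodovinyl group (iodine on C4) | CC(=O)O[C@H]1[C@@H](C)[C@@H]([C@H](OC(C)=O)[C@]3(O)[C@@H](C#CCO)OC(=O)[C@@H]3C)[C@](C)([C@H](O)/C=C\I)[C@@H]2O[C@H]12
F7 | step 22 | iodo stannane: C4 iodide and C5 tributylstannane (tin cis to C7) | CC(=O)O[C@H]1[C@@H](C)[C@@H]([C@H](OC(C)=O)[C@]3(O)[C@@H](/C=C(\[Sn](CCCC)(CCCC)CCCC)CO)OC(=O)[C@@H]3C)[C@](C)([C@H](O)/C=C\I)[C@@H]2O[C@H]12
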